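## The problem

The target 16 is an achiral, unsymmetrical diaryl ether. Ring A is a methyl 2-hydroxy-4-methylbenzoate whose C6 carries the bridging oxygen. Ring B carries that oxygen on C1, between C2 (CH2OH) and C6 (O-prenyl), with a methoxy group on C4. The C–O–C bridge therefore has three ortho substituents and joins two electron-rich rings, which is where copper-mediated or nucleophilic aromatic C–O coupling is least dependable. There is no stereocentre to set; the one stereogenic atom on the route is a transient spiro carbon that controls nothing and is erased. The selectivity questions are regiochemical: the three oxygens of ring B (aryl ether at C1, methyl ether at C4, prenyl ether at C6) and the two of ring A (free OH at C2, aryl ether at C6) must each receive a different partner. The fragile groups are the aryl prenyl ether (acid, Lewis acid, hydrogenation, heat), the benzylic alcohol on an oxygenated ring, and the methyl ester next to a phenol. They call for late prenylation and a non-acidic unmasking. The enabling feature is that ring A's ether oxygen (on C6) and ester carbon (on C1) are ortho, so with ring B C1 they can be closed into a benzofuran-3-one whose C2 is ring B C1. Ring B's oxygens at C4 and C6 are then the carbonyls of a cyclohexane-1,3-dione, and its C2–C3 edge with the CH2O branch maps onto a 4-oxygenated but-2-ynoate. Ring B can thus be grown on furanone C2 from an acetyl group and an alkynoate, and its later aromatisation pays for releasing the furanone carbonyl as the methyl ester.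

## Retrosynthesis

**16 ⇒ 15.** The two O–protecting-group bonds are cut last. The ring A phenol is held as a SEM acetal and the benzylic oxygen as a TBDPS ether, both fluoride-labile. One non-acidic step therefore uncovers 16. Acid-labile masking would put the prenyl ether and the benzylic alcohol at risk, and hydrogenolysis would reduce the prenyl alkene. The forward step only has to leave the ester and the allylic ether alone.

**15 ⇒ 13 + 14.** The O–CH2 bond of the prenyl ether is cut. It is placed as the last constructive step because this ether is the most sensitive group. Phenol 13 carries only one free hydroxyl (ring B C6), so the alkylation with 14 has no regiochemical question.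

**13 ⇒ 12.** In the reverse sense the ester carbon of ring A is reconnected to ring B C1, which dearomatises ring B into the spiro dienone 12. This is preferred over the obvious neighbour, cutting the aryl–O bond into two arenes, because that bond would have to be made between a doubly ortho-substituted, electron-rich ring B carbon and a phenol ortho to an ester. In 12 the ether oxygen sits on an sp3 carbon. Forward, methanolysis must attack the furanone carbonyl; the carbanion that leaves is the phenoxide of an aromatic ring B, so the C6 oxygen appears free and already distinguished from the C4 methyl ether.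

**12 ⇒ 11.** The C4–O–CH3 bond is cut. Placing this cut before aromatisation is the point of the plan: in trione 11 the two dione oxygens differ strongly in their surroundings (C6 is next to the spiro carbon, C4 is flanked by two CH positions), whereas in a resorcinol-type ring B they would be two similar phenols. Forward, the enol ether must form at the distal oxygen only.

**11 ⇒ 5 + 9.** Ring B is opened at C1–C2 and C4–C5. This returns the acetylbenzofuranone 5, whose acetyl group supplies C5 and C6, and the alkynoate 9, which supplies C2, C3, C4 and the CH2O branch. The passage goes through the conjugate adduct 10. Cutting C1–C6 or C5–C6 instead would need an acyl anion equivalent or a less accessible ynone partner. Forward, the furanone enolate must react at carbon, at the β-carbon of 9, and the adduct must reach the geometry with the ester cis to the spiro carbon.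

**5 ⇒ 4 ⇒ 2 + 3, and 2 ⇒ 1.** The furanone C2–C3 bond is cut (Dieckmann closure of keto ester 4). Then the O–CH2 bond is cut (alkylation of phenol 2 with chloroacetone 3), and finally the SEM group is removed from 2 to give the symmetrical dihydroxy ester 1. The symmetry of 1 means that mono-protection needs no regiocontrol, and the hydrogen-bonded second hydroxyl resists over-reaction.

**9 ⇒ 7 ⇒ 6.** The alkyne–carboxyl bond is cut (carboxylation of the acetylide 8 derived from silyl ether 7) and then the O–Si bond, leading to propargyl alcohol 6. TBDPS is chosen over smaller silyl groups because it must survive the mildly acidic enol etherification as well as the alkoxide steps.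

## Roads not taken

**Alternative 1:** Ring A is cut at C1–C6 and C4–C5. Forward, the electron-poor pyrone A1 and the ring B ethynyl ether A2 would combine by (4+2) cycloaddition, and decarboxylative cycloreversion of the bridged lactone would give the benzene ring of the bis-silyl ether A3.
- Merits: the polarity of the two partners matches the required regiochemistry, the route is convergent, the oxygen pattern of ring B is fixed from the outset, and only a desilylation follows the union. In convergence and in the absence of any enol-ether regiochemistry this road is better.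
- Weak points: A2 has to be made from the fully differentiated, doubly ortho-substituted phenol A4 by a vinylation–elimination sequence under strongly basic conditions, and A4 is itself a multi-step problem of distinguishing three ring B oxygens. The cycloaddition and the extrusion need prolonged heating of a molecule that carries both an aryl prenyl ether (open to aromatic Claisen rearrangement onto C5) and a thermally delicate ynol ether.
- Comparison: the chosen plan offers ionic chemistry below 50 °C, cheap starting materials, a late prenylation, and no pre-built ring B arene.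

**Alternative 2:** Ring B is cut at C2–C3, C3–C4, C5–C6 and C1–C6. Forward, irradiation of the diazoketone A5 would give, by Wolff rearrangement, an aryloxyvinylketene. This would add methoxyacetylene A6 to give a cyclobutenone, which opens and recloses by 6π electrocyclisation to phenol A7. A7 is the counterpart of 13.
- Merits: the Danheiser benzannulation places OCH3 on C4 and OH on C6 by mechanism, with no ambiguity. In that respect it is better than the chosen plan, which depends on a selective enol etherification. It also makes the ether bond at an sp2 carbon of an enone and not of an arene.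
- Weak points: A5 is a β-aryloxy enone carrying a diazo ketone. It needs an addition–elimination of the ring A phenol and a diazo transfer, and is both acid- and light-sensitive. A6 is volatile and not easily handled. The photochemical step builds a pentasubstituted arene from a hindered, donor-substituted vinylketene, for which competing ketene dimerisation and poor throughput are likely.
- Comparison: the chosen plan reaches the same intermediate type from bulk chemicals by base-mediated steps, and has the depsidone detour in reserve should the enol etherification not be selective.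

**Alternative 3:** Ring A is cut at C2–C3. Forward, base would deprotonate a terminal methyl of the dienylidene malonate A8, and the extended enolate would attack the cis ester carbonyl with loss of methoxide, tautomerising to the salicylate A9.
- Merits: the closure needs only base, ring A's phenol is formed free so no protecting group is spent on it, and A9 is one desilylation from the target. In end-game length this road is better.
- Weak points: A8 requires addition–elimination of the hindered phenol A4 at a tetrasubstituted vinylic carbon, so the congested C–O bond formation avoided in the chosen plan returns in another form. A4 must again be made with all three oxygens differentiated. The prenyl ether is carried through the strongly basic vinylogous condensation, where deprotonation at the wrong site or conjugate addition of the base can compete.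
- Comparison: the chosen plan has a longer end-game, but it forms the ether bond by a simple alkylation and differentiates the ring B oxygens on the way.

Key step: step 6

Remark: 5 is written as its keto tautomer although it should exist largely as the 2-acetyl-3-hydroxybenzofuran enol, and 10–12 are racemic at the spiro carbon; neither matters, because that centre is destroyed in step 8.

## Route

Step 1
Reactants: 1 methyl 2,6-dihydroxy-4-methylbenzoate
Product: 2 methyl 2-hydroxy-4-methyl-6-{[2-(trimethylsilyl)ethoxy]methoxy}benzoate
Conditions: SEMCl (1.05 equiv), i-Pr2NEt, CH2Cl2, 0 °C → rt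
Reagents that add atoms: 2-(trimethylsilyl)ethoxymethyl chloride, C[Si](C)(C)CCOCCl
Why: O-alkylation of a phenol with an α-chloro ether (SEM protection); the two hydroxyls of 1 are equivalent, and after the first has reacted the second is held in a hydrogen bond to the ester carbonyl, so one equivalent of reagent should stop at the mono-ether.

Step 2
Reactants: 2 methyl 2-hydroxy-4-methyl-6-{[2-(trimethylsilyl)ethoxy]methoxy}benzoate; 3 chloroacetone
Product: 4 methyl 4-methyl-2-(2-oxopropoxy)-6-{[2-(trimethylsilyl)ethoxy]methoxy}benzoate
Conditions: K2CO3, KI (cat.), acetone, reflux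
Reagents that add atoms: none
Why: Williamson ether synthesis with an activated α-halo ketone under Finkelstein catalysis; the future diaryl ether oxygen is thereby bonded to an sp3 carbon by a routine alkylation.

Step 3
Reactants: 4 methyl 4-methyl-2-(2-oxopropoxy)-6-{[2-(trimethylsilyl)ethoxy]methoxy}benzoate
Product: 5 2-acetyl-6-methyl-4-{[2-(trimethylsilyl)ethoxy]methoxy}-1-benzofuran-3(2H)-one
Conditions: t-BuOK (2.2 equiv), THF, 0 °C → rt; then cold 1 M HCl
Reagents that add atoms: none
Why: Dieckmann-type intramolecular Claisen condensation of the O–CH2 carbanion onto the ortho ester (5-exo-trig), the standard route from O-acetonyl salicylates to 2-acyl-3-hydroxybenzofurans; the product is withdrawn as its stabilised enolate, and closure from the methyl terminus would need a seven-membered ring.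

Step 4
Reactants: 6 propargyl alcohol
Product: 7 tert-butyl(diphenyl)(prop-2-yn-1-yloxy)silane
Conditions: TBDPSCl, imidazole, CH2Cl2, 0 °C → rt
Reagents that add atoms: tert-butyl(chloro)diphenylsilane, CC(C)(C)[Si](Cl)(c1ccccc1)c1ccccc1
Why: Routine silylation of a primary alcohol; TBDPS is chosen because it tolerates both the alkoxide steps and the mildly acidic enol etherification later.

Step 5
Reactants: 7 tert-butyl(diphenyl)(prop-2-yn-1-yloxy)silane
Product: 9 methyl 4-{[tert-butyl(diphenyl)silyl]oxy}but-2-ynoate, via lithium acetylide 8 (not isolated)
Conditions: n-BuLi, THF, −78 °C; then ClCO2Me, −78 → 0 °C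
Reagents that add atoms: n-butyllithium, [Li]CCCC (lithium is held only in 8); methyl chloroformate, COC(=O)Cl
Why: Deprotonation of the terminal alkyne and C-acylation of the acetylide with a chloroformate, the usual preparation of 4-silyloxybut-2-ynoates.

Step 6
Reactants: 5 2-acetyl-6-methyl-4-{[2-(trimethylsilyl)ethoxy]methoxy}-1-benzofuran-3(2H)-one; 9 methyl 4-{[tert-butyl(diphenyl)silyl]oxy}but-2-ynoate
Product: 11 racemic 6′-({[tert-butyl(diphenyl)silyl]oxy}methyl)-6-methyl-4-{[2-(trimethylsilyl)ethoxy]methoxy}-3H-spiro[1-benzofuran-2,1′-cyclohex-5′-ene]-2′,3,4′-trione, via Michael adduct 10 (not isolated)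
Conditions: t-BuOK (0.2 equiv), t-BuOH–THF, 0 °C → rt; then t-BuOK (2.5 equiv), THF, 0 → 40 °C; then cold 1 M HCl
Reagents that add atoms: none
Why: Catalytic alkoxide forms the doubly stabilised 3-oxidobenzofuran enolate of 5, which adds through C2 to the β-carbon of alkynoate 9 (Michael addition), creating ring B C1–C2 and the quaternary spiro carbon. The E and Z adducts interconvert under the base by reversible addition and through the γ-deprotonated dienolate, and only the Z isomer 10, with the ester cis to the spiro carbon, can react further. Excess t-BuOK then forms the acetyl methyl enolate, which attacks the ester in a 6-(enolendo)-exo-trig Claisen (Dieckmann-type) closure, making C4–C5 with loss of methoxide. The closest known reaction types are the consecutive Michael–Claisen (3+3) synthesis of cyclohexane-1,3-diones from methyl ketones and unsaturated esters, and the Michael–Dieckmann spiroannulation of 2-acyl- and 2-carboalkoxybenzofuran-3-ones that leads to grisan triones. The step needs C- over O-attack of the ambident enolate and β-attack on the alkynoate: the soft acceptor and the polarisation by the ester favour both, and an O-adduct or E-adduct can revert, whereas the trione is removed irreversibly as its vinylogous carboxylate, which also shields it from the liberated methoxide. No other ring closure is open to 10, since every alternative would be three- or four-membered. The bulky, weakly nucleophilic alkoxide is chosen so that retro-Claisen loss of the acetyl group from 10 does not compete. The spiro carbon is the only new stereocentre; nothing controls it, 11 is racemic, and the centre is destroyed in step 8.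

Step 7
Reactants: 11 racemic 6′-({[tert-butyl(diphenyl)silyl]oxy}methyl)-6-methyl-4-{[2-(trimethylsilyl)ethoxy]methoxy}-3H-spiro[1-benzofuran-2,1′-cyclohex-5′-ene]-2′,3,4′-trione
Product: 12 racemic 6′-({[tert-butyl(diphenyl)silyl]oxy}methyl)-4′-methoxy-6-methyl-4-{[2-(trimethylsilyl)ethoxy]methoxy}-3H-spiro[1-benzofuran-2,1′-cyclohexa-3′,5′-diene]-2′,3-dione
Conditions: HC(OMe)3, MeOH, CSA (5 mol %), 0 °C → rt; Et3N quench
Reagents that add atoms: methanol, CO; trimethyl orthoformate, COC(OC)OC (water scavenger and alternative methoxy donor)
Why: Acid-catalysed enol etherification of a cyclic 1,3-dione; methanol should add at the unhindered C4 terminus (C4′) of the protonated dione while C6 is shielded by the spiro carbon, the preference known for 4,4-disubstituted cyclohexane-1,3-diones and for grisan-2′,4′-diones, which give the distal enol ether under acid–alcohol conditions. The orthoformate removes water, and the brief, weakly acidic conditions should spare the SEM and TBDPS ethers.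

Step 8
Reactants: 12 racemic 6′-({[tert-butyl(diphenyl)silyl]oxy}methyl)-4′-methoxy-6-methyl-4-{[2-(trimethylsilyl)ethoxy]methoxy}-3H-spiro[1-benzofuran-2,1′-cyclohexa-3′,5′-diene]-2′,3-dione
Product: 13 methyl 2-[2-({[tert-butyl(diphenyl)silyl]oxy}methyl)-6-hydroxy-4-methoxyphenoxy]-4-methyl-6-{[2-(trimethylsilyl)ethoxy]methoxy}benzoate
Conditions: NaOMe (2 equiv), MeOH–THF, 0 °C → rt; then aq. NH4Cl
Reagents that add atoms: sodium methoxide, [Na+].[O-]C
Why: Retro-Claisen cleavage of a non-enolisable 1,3-diketone: methoxide adds to the furanone carbonyl and the bond to the spiro carbon breaks because the departing carbanion is the phenoxide of an aromatic ring B, the same nucleophilic opening by which grisadienediones pass into diphenyl ethers. Ring A's ester is returned, the C6 oxygen appears as the only free phenol, and the spiro stereocentre vanishes.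

Step 9
Reactants: 13 methyl 2-[2-({[tert-butyl(diphenyl)silyl]oxy}methyl)-6-hydroxy-4-methoxyphenoxy]-4-methyl-6-{[2-(trimethylsilyl)ethoxy]methoxy}benzoate; 14 prenyl bromide (1-bromo-3-methylbut-2-ene)
Product: 15 methyl 2-{2-({[tert-butyl(diphenyl)silyl]oxy}methyl)-4-methoxy-6-[(3-methylbut-2-en-1-yl)oxy]phenoxy}-4-methyl-6-{[2-(trimethylsilyl)ethoxy]methoxy}benzoate
Conditions: K2CO3, acetone, rt → 40 °C
Reagents that add atoms: none
Why: Williamson O-alkylation of the single free phenol with a primary allylic bromide; all other hydroxyls are masked, and the mild carbonate conditions should not touch the ester or the silyl ethers.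

Step 10
Reactants: 15 methyl 2-{2-({[tert-butyl(diphenyl)silyl]oxy}methyl)-4-methoxy-6-[(3-methylbut-2-en-1-yl)oxy]phenoxy}-4-methyl-6-{[2-(trimethylsilyl)ethoxy]methoxy}benzoate
Product: 16 methyl 2-hydroxy-6-{2-(hydroxymethyl)-4-methoxy-6-[(3-methylbut-2-en-1-yl)oxy]phenoxy}-4-methylbenzoate (CNP0532721.0)
Conditions: TBAF (6 equiv), THF–DMPU, 4 Å MS, 50 °C; then aq. NH4Cl
Reagents that add atoms: none
Why: Fluoride-mediated desilylation of the TBDPS ether and fluoride-induced fragmentation of the aryl SEM ether (loss of fluorotrimethylsilane, ethene and formaldehyde) in one operation; no acid is used, so the prenyl ether, the benzylic alcohol and the methyl ester should persist.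

## Compound list

1 | methyl 2,6-dihydroxy-4-methylbenzoate | COC(=O)c1c(O)cc(C)cc1O | starting material
2 | methyl 2-hydroxy-4-methyl-6-{[2-(trimethylsilyl)ethoxy]methoxy}benzoate | COC(=O)c1c(O)cc(C)cc1OCOCC[Si](C)(C)C | intermediate
3 | chloroacetone | CC(=O)CCl | starting material
4 | methyl 4-methyl-2-(2-oxopropoxy)-6-{[2-(trimethylsilyl)ethoxy]methoxy}benzoate | COC(=O)c1c(OCC(C)=O)cc(C)cc1OCOCC[Si](C)(C)C | intermediate
5 | 2-acetyl-6-methyl-4-{[2-(trimethylsilyl)ethoxy]methoxy}-1-benzofuran-3(2H)-one (racemic keto form; largely the enol tautomer) | CC(=O)C1Oc2cc(C)cc(OCOCC[Si](C)(C)C)c2C1=O | intermediate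
6 | propargyl alcohol | C#CCO | starting material
7 | tert-butyl(diphenyl)(prop-2-yn-1-yloxy)silane | C#CCO[Si](c1ccccc1)(c1ccccc1)C(C)(C)C | intermediate
8 | (3-{[tert-butyl(diphenyl)silyl]oxy}prop-1-yn-1-yl)lithium | [Li]C#CCO[Si](c1ccccc1)(c1ccccc1)C(C)(C)C | intermediate
9 | methyl 4-{[tert-butyl(diphenyl)silyl]oxy}but-2-ynoate | COC(=O)C#CCO[Si](c1ccccc1)(c1ccccc1)C(C)(C)C | intermediate
10 | methyl (2Z)-3-(2-acetyl-6-methyl-3-oxo-4-{[2-(trimethylsilyl)ethoxy]methoxy}-2,3-dihydro-1-benzofuran-2-yl)-4-{[tert-butyl(diphenyl)silyl]oxy}but-2-enoate (racemic) | COC(=O)/C=C(/CO[Si](c1ccccc1)(c1ccccc1)C(C)(C)C)C1(C(C)=O)Oc2cc(C)cc(OCOCC[Si](C)(C)C)c2C1=O | intermediate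
11 | racemic 6′-({[tert-butyl(diphenyl)silyl]oxy}methyl)-6-methyl-4-{[2-(trimethylsilyl)ethoxy]methoxy}-3H-spiro[1-benzofuran-2,1′-cyclohex-5′-ene]-2′,3,4′-trione | O=C1c2c(OCOCC[Si](C)(C)C)cc(C)cc2OC13C(CO[Si](c4ccccc4)(c4ccccc4)C(C)(C)C)=CC(=O)CC3=O | intermediate
12 | racemic 6′-({[tert-butyl(diphenyl)silyl]oxy}methyl)-4′-methoxy-6-methyl-4-{[2-(trimethylsilyl)ethoxy]methoxy}-3H-spiro[1-benzofuran-2,1′-cyclohexa-3′,5′-diene]-2′,3-dione | O=C1c2c(OCOCC[Si](C)(C)C)cc(C)cc2OC13C(CO[Si](c4ccccc4)(c4ccccc4)C(C)(C)C)=CC(OC)=CC3=O | intermediate
13 | methyl 2-[2-({[tert-butyl(diphenyl)silyl]oxy}methyl)-6-hydroxy-4-methoxyphenoxy]-4-methyl-6-{[2-(trimethylsilyl)ethoxy]methoxy}benzoate | COC(=O)c1c(OCOCC[Si](C)(C)C)cc(C)cc1Oc1c(CO[Si](c2ccccc2)(c2ccccc2)C(C)(C)C)cc(OC)cc1O | intermediate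
14 | prenyl bromide (1-bromo-3-methylbut-2-ene) | CC(C)=CCBr | starting material
15 | methyl 2-{2-({[tert-butyl(diphenyl)silyl]oxy}methyl)-4-methoxy-6-[(3-methylbut-2-en-1-yl)oxy]phenoxy}-4-methyl-6-{[2-(trimethylsilyl)ethoxy]methoxy}benzoate | COC(=O)c1c(OCOCC[Si](C)(C)C)cc(C)cc1Oc1c(CO[Si](c2ccccc2)(c2ccccc2)C(C)(C)C)cc(OC)cc1OCC=C(C)C | intermediate
16 | methyl 2-hydroxy-6-{2-(hydroxymethyl)-4-methoxy-6-[(3-methylbut-2-en-1-yl)oxy]phenoxy}-4-methylbenzoate | COC(=O)c1c(O)cc(C)cc1Oc1c(CO)cc(OC)cc1OCC=C(C)C | target

## Step count and risks

Total: 10 steps. Longest linear sequence: 8 steps (1, 2, 3, 6, 7, 8, 9, 10); the alkynoate branch (steps 4 and 5) joins at step 6.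

**Step 6 (key step).** The most likely failure is that the reversible conjugate addition stalls, at the O-adduct or at the E geometry, at the hindered β-carbon of a weakly electrophilic alkynoate. Alkoxide-induced loss of the acetyl group from the non-enolisable diketone could then outrun the Claisen closure. The fallback reverses the roles of the Claisen partners; it sets out from 2 and 7 and comes back at 11. Alkylation of 2 with methyl bromoacetate (K2CO3, acetone) would give methyl 2-(2-methoxy-2-oxoethoxy)-4-methyl-6-{[2-(trimethylsilyl)ethoxy]methoxy}benzoate F1. Dieckmann closure (t-BuOK, THF) would give the 2-carbomethoxybenzofuranone F2. Acylation of the acetylide 8 from 7 with N-methoxy-N-methylacetamide would give the ynone 5-{[tert-butyl(diphenyl)silyl]oxy}pent-3-yn-2-one F3, a much stronger acceptor than 9. Carbonate-catalysed Michael addition of F2 to F3 would give the adduct F4. t-BuOK would then close ring B by attack of the methyl ketone enolate on the ester at the spiro carbon (C5–C6 formed instead of C4–C5), leading to the same trione 11.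

**Step 7.** The likely failure is loss of regiocontrol between the two enol oxygens (etherification at C2′ as well as at C4′), together with slow erosion of the SEM acetal under the acid. The fallback sets out from 11 and comes back at 13. Heating 11 in toluene should bring about the grisadienedione–depsidone rearrangement: a 1,3-shift of the furanone acyl group from the spiro carbon to the adjacent carbonyl oxygen, driven by aromatisation of ring B. This would give the hydroxy depsidone F5, in which the C6 oxygen is tied up in the lactone and only the C4 hydroxyl is free. Methylation (MeI, K2CO3, acetone) would give the methoxy depsidone F6, and methanolysis of the aryl ester (NaOMe, MeOH) would open the lactone to 13 with the regiochemistry fixed by constitution.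

**Step 8.** The likely failure is misdirected attack of methoxide on the dienone carbonyl next to the spiro carbon, which would fragment ring B, or slow cleavage accompanied by desilylation. The fallback sets out from 12 and comes back at 13. Thermal acyl shift of 12 (toluene, reflux), with no external nucleophile present, would give the methoxy depsidone F7 (the same constitution as F6). Its lactone offers methoxide a single reactive carbonyl and should open under K2CO3 in MeOH to 13.

**Step 10.** The likely failure is incomplete fluoride cleavage of the aryl SEM ether, recapture of the released formaldehyde by the phenoxide, or ester hydrolysis by wet fluoride at 50 °C. The fallback changes the order so that acid can be used before the prenyl ether exists; it sets out from 13 and comes back at 16. Aqueous HCl in THF at 40 °C would remove both protecting groups from 13 to give the triol methyl 2-hydroxy-6-[2-hydroxy-6-(hydroxymethyl)-4-methoxyphenoxy]-4-methylbenzoate F8. One equivalent of 14 with K2CO3 in acetone at rt should then alkylate the unchelated ring B phenol in preference to the hydrogen-bonded salicylate hydroxyl and the benzylic alcohol, giving 16 directly.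

## Further compounds

F1 | step 6 | methyl 2-(2-methoxy-2-oxoethoxy)-4-methyl-6-{[2-(trimethylsilyl)ethoxy]methoxy}benzoate | COC(=O)COc1cc(C)cc(OCOCC[Si](C)(C)C)c1C(=O)OC
F2 | step 6 | methyl 6-methyl-3-oxo-4-{[2-(trimethylsilyl)ethoxy]methoxy}-2,3-dihydro-1-benzofuran-2-carboxylate (racemic, enolisable) | COC(=O)C1Oc2cc(C)cc(OCOCC[Si](C)(C)C)c2C1=O
F3 | step 6 | 5-{[tert-butyl(diphenyl)silyl]oxy}pent-3-yn-2-one | CC(=O)C#CCO[Si](c1ccccc1)(c1ccccc1)C(C)(C)C
F4 | step 6 | methyl 2-[(2Z)-1-{[tert-butyl(diphenyl)silyl]oxy}-4-oxopent-2-en-2-yl]-6-methyl-3-oxo-4-{[2-(trimethylsilyl)ethoxy]methoxy}-2,3-dihydro-1-benzofuran-2-carboxylate (racemic) | CC(=O)/C=C(/CO[Si](c1ccccc1)(c1ccccc1)C(C)(C)C)C1(C(=O)OC)Oc2cc(C)cc(OCOCC[Si](C)(C)C)c2C1=O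
F5 | step 7 | 6-({[tert-butyl(diphenyl)silyl]oxy}methyl)-8-hydroxy-3-methyl-1-{[2-(trimethylsilyl)ethoxy]methoxy}-11H-dibenzo[b,e][1,4]dioxepin-11-one | O=C1Oc2cc(O)cc(CO[Si](c3ccccc3)(c3ccccc3)C(C)(C)C)c2Oc2cc(C)cc(OCOCC[Si](C)(C)C)c12
F6 | step 7 | 6-({[tert-butyl(diphenyl)silyl]oxy}methyl)-8-methoxy-3-methyl-1-{[2-(trimethylsilyl)ethoxy]methoxy}-11H-dibenzo[b,e][1,4]dioxepin-11-one | O=C1Oc2cc(OC)cc(CO[Si](c3ccccc3)(c3ccccc3)C(C)(C)C)c2Oc2cc(C)cc(OCOCC[Si](C)(C)C)c12
F7 | step 8 | 6-({[tert-butyl(diphenyl)silyl]oxy}methyl)-8-methoxy-3-methyl-1-{[2-(trimethylsilyl)ethoxy]methoxy}-11H-dibenzo[b,e][1,4]dioxepin-11-one (same constitution as F6) | O=C1Oc2cc(OC)cc(CO[Si](c3ccccc3)(c3ccccc3)C(C)(C)C)c2Oc2cc(C)cc(OCOCC[Si](C)(C)C)c12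
F8 | step 10 | methyl 2-hydroxy-6-[2-hydroxy-6-(hydroxymethyl)-4-methoxyphenoxy]-4-methylbenzoate | COC(=O)c1c(O)cc(C)cc1Oc1c(CO)cc(OC)cc1O
A1 | alternative 1 | methyl 4-{[tert-butyl(dimethyl)silyl]oxy}-6-methyl-2-oxo-2H-pyran-3-carboxylate | COC(=O)C1=C(O[Si](C)(C)C(C)(C)C)C=C(C)OC1=O
A2 | alternative 1 | tert-butyl({2-(ethynyloxy)-5-methoxy-3-[(3-methylbut-2-en-1-yl)oxy]phenyl}methoxy)dimethylsilane | C#COc1c(CO[Si](C)(C)C(C)(C)C)cc(OC)cc1OCC=C(C)C
A3 | alternative 1 | methyl 2-{[tert-butyl(dimethyl)silyl]oxy}-6-{2-({[tert-butyl(dimethyl)silyl]oxy}methyl)-4-methoxy-6-[(3-methylbut-2-en-1-yl)oxy]phenoxy}-4-methylbenzoate | COC(=O)c1c(O[Si](C)(C)C(C)(C)C)cc(C)cc1Oc1c(CO[Si](C)(C)C(C)(C)C)cc(OC)cc1OCC=C(C)C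
A4 | alternative 1 | 2-({[tert-butyl(dimethyl)silyl]oxy}methyl)-4-methoxy-6-[(3-methylbut-2-en-1-yl)oxy]phenol | Oc1c(CO[Si](C)(C)C(C)(C)C)cc(OC)cc1OCC=C(C)C
A5 | alternative 2 | methyl 2-{[(1E)-2-({[tert-butyl(dimethyl)silyl]oxy}methyl)-4-diazo-3-oxobut-1-en-1-yl]oxy}-6-(methoxymethoxy)-4-methylbenzoate | COC(=O)c1c(OCOC)cc(C)cc1O/C=C(\CO[Si](C)(C)C(C)(C)C)C(=O)C=[N+]=[N-]
A6 | alternative 2 | methoxyacetylene | COC#C
A7 | alternative 2 | methyl 2-[2-({[tert-butyl(dimethyl)silyl]oxy}methyl)-6-hydroxy-4-methoxyphenoxy]-6-(methoxymethoxy)-4-methylbenzoate | COC(=O)c1c(OCOC)cc(C)cc1Oc1c(CO[Si](C)(C)C(C)(C)C)cc(OC)cc1O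
A8 | alternative 3 | dimethyl 2-(1-{2-({[tert-butyl(dimethyl)silyl]oxy}methyl)-4-methoxy-6-[(3-methylbut-2-en-1-yl)oxy]phenoxy}-3-methylbut-2-en-1-ylidene)propanedioate | COC(=O)C(C(=O)OC)=C(Oc1c(CO[Si](C)(C)C(C)(C)C)cc(OC)cc1OCC=C(C)C)C=C(C)C
A9 | alternative 3 | methyl 2-{2-({[tert-butyl(dimethyl)silyl]oxy}methyl)-4-methoxy-6-[(3-methylbut-2-en-1-yl)oxy]phenoxy}-6-hydroxy-4-methylbenzoate | COC(=O)c1c(O)cc(C)cc1Oc1c(CO[Si](C)(C)C(C)(C)C)cc(OC)cc1OCC=C(C)C
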